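**Retrosynthetic overview**
- The carboxyl group comes last, from an alkenyl triflate by Pd-catalysed hydroxycarbonylation, so no protecting group is needed; before that: Shi epoxidation of the E C5=C6 alkene, oxidative benzoylation with benzaldehyde, and CBS reduction of the C11 ketone.
- The enol triflate comes from an eleven-membered 1,3-dione (carbonyls at C9 and C11).
- Key step: the dione comes from a cyclohexanone carrying a 1-tosyloxy-4-oxopentyl chain by ring expansion. An intramolecular aldol (C10 to C11) is followed by Grob fragmentation of the C11–C5 bond, inserting five carbons and forming the E alkene.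
- The keto tosylate comes from 2-methylcyclohexanone by methylation, aldol with pent-4-enal, chelate-controlled C5 methylation, tosylation and Wacker oxidation.
- Ring order: six-membered ring (from the starting ketone), then a transient six–seven bicycle, then the eleven-membered carbocycle, then the oxirane.

Assumption: ring atoms are numbered C1 (CMe2), C2–C4 (CH2), C5 (epoxide C–Me), C6 (epoxide CH), C7, C8 (CH2), C9 (C–CO2H), C10 (=CH), C11 (CHOBz); the target is then 5R,6R,11R with CO2H trans to C11 across C9=C10 (C8 and C11 cis), and racemic intermediates are drawn as one enantiomer.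

**Route**

Step 1
Reactants: 1 2-methylcyclohexan-1-one
Product: 2 2,2-dimethylcyclohexan-1-one
Conditions: KH, THF, 25 °C; BEt3; MeI, 25 °C
Reagents that add atoms: iodomethane, CI
Why: Potassium enoxyborate alkylation: KH gives the equilibrated, more substituted enolate and BEt3 suppresses proton exchange and polyalkylation, so MeI enters at the methyl-bearing carbon (minor 2,6-isomer removed by distillation); no stereocentre remains.

Step 2
Reactants: 2 2,2-dimethylcyclohexan-1-one; 3 pent-4-enal
Product: 5 rac-(6S)-6-[(1R)-1-hydroxypent-4-en-1-yl]-2,2,6-trimethylcyclohexan-1-one, via lithium aldolate 4 (not isolated)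
Conditions: LiN(iPr)2 (1.05 equiv), THF, −78 °C; 3; LiN(iPr)2 (1.5 equiv), −78 to −30 °C; MeI, DMPU, −78 to −20 °C; H2O
Reagents that add atoms: iodomethane, CI
Why: Directed aldol addition followed by a Fráter–Seebach-type alkylation: the only enolisable position of 2 adds to the aldehyde, the lithium aldolate is deprotonated again to a chelated enolate–alkoxide, and MeI attacks the face anti to the butenyl chain, which sets methyl anti to OH (6S*,1′R*); the syn/anti ratio of 4 does not matter because its ring stereocentre is planarised in the dianion.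

Step 3
Reactants: 5 rac-(6S)-6-[(1R)-1-hydroxypent-4-en-1-yl]-2,2,6-trimethylcyclohexan-1-one
Product: 6 rac-(1R)-1-[(1S)-1,3,3-trimethyl-2-oxocyclohexyl]pent-4-en-1-yl 4-methylbenzenesulfonate
Conditions: TsCl, Et3N, Me3N·HCl (10 mol %), CH2Cl2, 0 °C
Reagents that add atoms: 4-methylbenzenesulfonyl chloride, Cc1ccc(cc1)S(Cl)(=O)=O
Why: Amine-catalysed O-sulfonylation of the hindered secondary alcohol with retention; a tosylate is used because it has no acidic α-hydrogens for the strong base of step 5, the quaternary α-carbon excludes β-elimination, and retro-aldol is no longer possible once oxygen is sulfonylated.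

Step 4
Reactants: 6 rac-(1R)-1-[(1S)-1,3,3-trimethyl-2-oxocyclohexyl]pent-4-en-1-yl 4-methylbenzenesulfonate
Product: 7 rac-(1R)-4-oxo-1-[(1S)-1,3,3-trimethyl-2-oxocyclohexyl]pentyl 4-methylbenzenesulfonate
Conditions: PdCl2 (10 mol %), CuCl (1 equiv), O2 (1 atm), DMF/H2O 7:1, 25 °C
Reagents that add atoms: water, O
Why: Tsuji–Wacker oxidation converts the terminal alkene into the methyl ketone (Markovnikov hydroxypalladation); the tosylate and the non-enolisable ring ketone are inert and no stereocentre is touched.

Step 5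
Reactants: 7 rac-(1R)-4-oxo-1-[(1S)-1,3,3-trimethyl-2-oxocyclohexyl]pentyl 4-methylbenzenesulfonate
Product: 9 (6E)-7,11,11-trimethylcycloundec-6-ene-1,3-dione, via bicyclic potassium alkoxide 8 (not isolated)
Conditions: KN(SiMe3)2 (2.3 equiv), THF (0.02 M), −78 to 0 °C; AcOH
Reagents that add atoms: none
Why: Proposed new method: enolate-triggered Grob ring expansion (net insertion of five carbons into a cyclohexanone), in which the kinetic potassium enolate of the methyl ketone adds reversibly (7-exo) to the non-enolisable ring carbonyl C11 and the tertiary alkoxide 8, with C11–C5 antiperiplanar to C6–OTs, fragments irreversibly, draining the unfavourable aldol equilibrium while the second equivalent of base stores the product as its dione enolate; because methyl and OTs are cis on the seven-membered ring (step 2), the concerted anti fragmentation can only give the 6E alkene and both old stereocentres vanish; the closest known reaction type is the Wharton–Grob fragmentation of γ-sulfonyloxy alkoxides made by adding hydride or organolithium reagents to β-sulfonyloxy ketones, here triggered instead by an intramolecular aldol addition.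

Step 6
Reactants: 9 (6E)-7,11,11-trimethylcycloundec-6-ene-1,3-dione
Product: 10 (1E,8E)-4,4,8-trimethyl-3-oxocycloundeca-1,8-dien-1-yl trifluoromethanesulfonate
Conditions: Tf2O (1.1 equiv), Et3N (1.5 equiv), CH2Cl2, −78 °C
Reagents that add atoms: trifluoromethanesulfonic anhydride, O=S(=O)(OS(=O)(=O)C(F)(F)F)C(F)(F)F
Why: O-Sulfonylation of the 1,3-dione enolate: the C9 oxygen reacts because the C11 oxygen is shielded by the gem-dimethyl group, and the medium-ring enolate is expected to be cisoid within the ring (as in dimedone), which places OTf trans to the C11 carbonyl (C8 and C11 cis) and so fixes the geometry of the future acrylic acid.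

Step 7
Reactants: 10 (1E,8E)-4,4,8-trimethyl-3-oxocycloundeca-1,8-dien-1-yl trifluoromethanesulfonate
Product: 11 (1E,3R,8E)-3-hydroxy-4,4,8-trimethylcycloundeca-1,8-dien-1-yl trifluoromethanesulfonate
Conditions: (S)-1-methyl-3,3-diphenyltetrahydro-1H,3H-pyrrolo[1,2-c][1,3,2]oxazaborole (20 mol %), catecholborane (1.8 equiv), toluene, −78 °C; MeOH, aq NaHCO3
Reagents that add atoms: none
Why: Corey–Bakshi–Shibata reduction: boron binds the carbonyl lone pair on the side of the flat CH= group, away from quaternary C1 (the large group, as with tert-alkyl ketones), so the (S)-catalyst should deliver hydride to give 11R; catecholborane at −78 °C gives 1,2-reduction without hydroborating the alkene or touching the enol triflate.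

Step 8
Reactants: 11 (1E,3R,8E)-3-hydroxy-4,4,8-trimethylcycloundeca-1,8-dien-1-yl trifluoromethanesulfonate; 12 benzaldehyde
Product: 13 (1R,2E,6E)-7,11,11-trimethyl-3-[(trifluoromethanesulfonyl)oxy]cycloundeca-2,6-dien-1-yl benzoate
Conditions: 12 (2 equiv), 1,4-dimethyl-4H-1,2,4-triazol-1-ium iodide (10 mol %), DBU (1.1 equiv), 3,3',5,5'-tetra-tert-butyl-4,4'-diphenoquinone (1.2 equiv), THF, 25 °C
Reagents that add atoms: none
Why: Oxidative N-heterocyclic-carbene-catalysed esterification: the Breslow intermediate from benzaldehyde is oxidised by the quinone to a benzoyl azolium ion that acylates the DBU-activated alcohol; the C–O bond of the stereocentre is not broken, so 11R is kept.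

Step 9
Reactants: 13 (1R,2E,6E)-7,11,11-trimethyl-3-[(trifluoromethanesulfonyl)oxy]cycloundeca-2,6-dien-1-yl benzoate
Product: 14 (1R,4E,6R,11R)-7,7,11-trimethyl-4-[(trifluoromethanesulfonyl)oxy]-12-oxabicyclo[9.1.0]dodec-4-en-6-yl benzoate
Conditions: 1,2:4,5-di-O-isopropylidene-β-D-erythro-2,3-hexodiulo-2,6-pyranose (30 mol %), KHSO5 (as 2KHSO5·KHSO4·K2SO4), K2CO3, Bu4NHSO4, MeCN/CH2(OMe)2/aq buffer pH 10.5, 0 °C
Reagents that add atoms: KHSO5, [K+].[O-]S(=O)(=O)OO
Why: Shi asymmetric epoxidation: the dioxirane of the D-fructose-derived ketone attacks only the electron-rich trisubstituted alkene (the enol triflate alkene is electron-poor) through the spiro transition state that gives R,R-epoxides from E-trisubstituted alkenes, so C5 and C6 are set 5R,6R (trans epoxide from the E alkene) under catalyst control.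

Step 10
Reactants: 14 (1R,4E,6R,11R)-7,7,11-trimethyl-4-[(trifluoromethanesulfonyl)oxy]-12-oxabicyclo[9.1.0]dodec-4-en-6-yl benzoate
Product: 15 (1R,4E,6R,11R)-6-(benzoyloxy)-7,7,11-trimethyl-12-oxabicyclo[9.1.0]dodec-4-ene-4-carboxylic acid
Conditions: Pd(OAc)2 (5 mol %), Fe(C5H4PPh2)2 (6 mol %), CO (1 atm), KOAc (4 equiv), DMF, 25 °C; H2O, pH 4 buffer
Reagents that add atoms: carbon monoxide, [C-]#[O+]; water, O
Why: Palladium-catalysed hydroxycarbonylation of an alkenyl triflate (oxidative addition, CO insertion, acetate capture to a mixed anhydride, hydrolysis) with retention of alkene geometry; at room temperature under CO the zerovalent palladium should leave the hindered allylic benzoate and the isolated epoxide alone.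

**Compound list**
1 | 2-methylcyclohexan-1-one (racemic) | CC1CCCCC1=O | starting material
2 | 2,2-dimethylcyclohexan-1-one | CC1(C)CCCCC1=O | intermediate
3 | pent-4-enal | C=CCCC=O | starting material
4 | lithium aldolate of 6-(1-hydroxypent-4-en-1-yl)-2,2-dimethylcyclohexan-1-one (diastereomer mixture, not isolated) | CC1(C)CCCC(C([O-])CCC=C)C1=O.[Li+] | intermediate
5 | rac-(6S)-6-[(1R)-1-hydroxypent-4-en-1-yl]-2,2,6-trimethylcyclohexan-1-one | CC1(C)CCC[C@@](C)([C@H](O)CCC=C)C1=O | intermediate
6 | rac-(1R)-1-[(1S)-1,3,3-trimethyl-2-oxocyclohexyl]pent-4-en-1-yl 4-methylbenzenesulfonate | CC1(C)CCC[C@@](C)([C@H](OS(=O)(=O)c2ccc(C)cc2)CCC=C)C1=O | intermediate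
7 | rac-(1R)-4-oxo-1-[(1S)-1,3,3-trimethyl-2-oxocyclohexyl]pentyl 4-methylbenzenesulfonate | CC1(C)CCC[C@@](C)([C@H](OS(=O)(=O)c2ccc(C)cc2)CCC(C)=O)C1=O | intermediate
8 | potassium rac-(9R,9aS)-4,4,9a-trimethyl-6-oxo-9-(tosyloxy)decahydro-4aH-benzo[7]annulen-4a-olate (ring-fusion epimers, not isolated) | CC1(C)CCC[C@@]2(C)[C@H](OS(=O)(=O)c3ccc(C)cc3)CCC(=O)CC12[O-].[K+] | intermediate
9 | (6E)-7,11,11-trimethylcycloundec-6-ene-1,3-dione | CC1(C)CCC/C(C)=C/CCC(=O)CC1=O | intermediate
10 | (1E,8E)-4,4,8-trimethyl-3-oxocycloundeca-1,8-dien-1-yl trifluoromethanesulfonate | CC1(C)CCC/C(C)=C/CC/C(OS(=O)(=O)C(F)(F)F)=C\C1=O | intermediate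
11 | (1E,3R,8E)-3-hydroxy-4,4,8-trimethylcycloundeca-1,8-dien-1-yl trifluoromethanesulfonate | CC1(C)CCC/C(C)=C/CC/C(OS(=O)(=O)C(F)(F)F)=C\[C@H]1O | intermediate
12 | benzaldehyde | O=Cc1ccccc1 | starting material
13 | (1R,2E,6E)-7,11,11-trimethyl-3-[(trifluoromethanesulfonyl)oxy]cycloundeca-2,6-dien-1-yl benzoate | CC1(C)CCC/C(C)=C/CC/C(OS(=O)(=O)C(F)(F)F)=C\[C@H]1OC(=O)c1ccccc1 | intermediate
14 | (1R,4E,6R,11R)-7,7,11-trimethyl-4-[(trifluoromethanesulfonyl)oxy]-12-oxabicyclo[9.1.0]dodec-4-en-6-yl benzoate | CC1(C)CCC[C@@]2(C)O[C@@H]2CC/C(OS(=O)(=O)C(F)(F)F)=C\[C@H]1OC(=O)c1ccccc1 | intermediate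
15 | (1R,4E,6R,11R)-6-(benzoyloxy)-7,7,11-trimethyl-12-oxabicyclo[9.1.0]dodec-4-ene-4-carboxylic acid (CNP0377917.1) | CC1(C)CCC[C@@]2(C)O[C@@H]2CC/C(C(=O)O)=C\[C@H]1OC(=O)c1ccccc1 | target

**Totals**
Total step count: 10. Longest linear sequence: 10 steps (1 to 15).

**Three steps most likely to fail**

Step 5 (the new ring expansion). The enolate may not add to the carbonyl flanked by two quaternary carbons, or it may scramble to the internal enolate (cyclopropane or five-membered-ring aldol products). The fallback splits the cascade into known reactions, setting out from 7. LiN(iPr)2 and Me3SiCl in THF at −78 °C give the kinetic silyl enol ether rac-(1R)-1-[(1S)-1,3,3-trimethyl-2-oxocyclohexyl]-4-[(trimethylsilyl)oxy]pent-4-en-1-yl 4-methylbenzenesulfonate F1. N-Bromosuccinimide in THF at 0 °C gives the bromomethyl ketone rac-(1R)-5-bromo-4-oxo-1-[(1S)-1,3,3-trimethyl-2-oxocyclohexyl]pentyl 4-methylbenzenesulfonate F2. SmI2 (2.2 equiv) in THF at −78 °C, a Reformatsky-type cyclisation with divalent samarium that closes rings onto hindered ketones and holds the aldolate as a chelate, gives the isolable bicyclic aldol rac-(9R,9aS)-4a-hydroxy-4,4,9a-trimethyl-6-oxodecahydro-1H-benzo[7]annulen-9-yl 4-methylbenzenesulfonate F3. KOtBu in t-BuOH/THF at 0 °C then effects a classical Wharton–Grob fragmentation, and the sequence comes back to the route at 9.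

Step 2 (one-pot aldol and chelate-controlled methylation). Second deprotonation of the hindered lithium aldolate may be slow, or retro-aldol may compete; the wrong diastereomer would give the 6Z macrocycle.

Step 6 (regio- and geometric selectivity of the enol triflate). Kinetic O-sulfonylation could give the ring-trans isomer or the C11 enol triflate. The fallback uses a derivative whose geometry can equilibrate, setting out from 9. Ph3P, I2 and Et3N in MeCN give the β-iodo enone (2E,6E)-3-iodo-7,11,11-trimethylcycloundeca-2,6-dien-1-one F4, which is equilibrated to the thermodynamic ring-cis isomer with NaI (cat.) in AcOH by reversible iodide addition–elimination. F4 is then carried through the conditions of steps 7, 8 and 9 to give the alcohol (1R,2E,6E)-3-iodo-7,11,11-trimethylcycloundeca-2,6-dien-1-ol F5, the benzoate (1R,2E,6E)-3-iodo-7,11,11-trimethylcycloundeca-2,6-dien-1-yl benzoate F6 and the epoxide (1R,4E,6R,11R)-4-iodo-7,7,11-trimethyl-12-oxabicyclo[9.1.0]dodec-4-en-6-yl benzoate F7. Hydroxycarbonylation of F7 under the conditions of step 10 comes back to the route at 15.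

**Further compounds**
F1 | step 5 | rac-(1R)-1-[(1S)-1,3,3-trimethyl-2-oxocyclohexyl]-4-[(trimethylsilyl)oxy]pent-4-en-1-yl 4-methylbenzenesulfonate | CC1(C)CCC[C@@](C)([C@H](OS(=O)(=O)c2ccc(C)cc2)CCC(=C)O[Si](C)(C)C)C1=O
F2 | step 5 | rac-(1R)-5-bromo-4-oxo-1-[(1S)-1,3,3-trimethyl-2-oxocyclohexyl]pentyl 4-methylbenzenesulfonate | CC1(C)CCC[C@@](C)([C@H](OS(=O)(=O)c2ccc(C)cc2)CCC(=O)CBr)C1=O
F3 | step 5 | rac-(9R,9aS)-4a-hydroxy-4,4,9a-trimethyl-6-oxodecahydro-1H-benzo[7]annulen-9-yl 4-methylbenzenesulfonate | CC1(C)CCC[C@@]2(C)[C@H](OS(=O)(=O)c3ccc(C)cc3)CCC(=O)CC12O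
F4 | step 6 | (2E,6E)-3-iodo-7,11,11-trimethylcycloundeca-2,6-dien-1-one | CC1(C)CCC/C(C)=C/CC/C(I)=C\C1=O
F5 | step 6 | (1R,2E,6E)-3-iodo-7,11,11-trimethylcycloundeca-2,6-dien-1-ol | CC1(C)CCC/C(C)=C/CC/C(I)=C\[C@H]1O
F6 | step 6 | (1R,2E,6E)-3-iodo-7,11,11-trimethylcycloundeca-2,6-dien-1-yl benzoate | CC1(C)CCC/C(C)=C/CC/C(I)=C\[C@H]1OC(=O)c1ccccc1
F7 | step 6 | (1R,4E,6R,11R)-4-iodo-7,7,11-trimethyl-12-oxabicyclo[9.1.0]dodec-4-en-6-yl benzoate | CC1(C)CCC[C@@]2(C)O[C@@H]2CC/C(I)=C\[C@H]1OC(=O)c1ccccc1
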